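## Retrosynthetic overview

1. Locants used: ring C14 is the stereocentre, then C1, C2=C3(Me), C4, C5, C6=C7(CO2H), C8, C9, C10=C11(Me), C12, C13; the side chain is C15(Me)=C16–C17–C18=C19Me2.
2. The acid is unveiled from a 14-membered β-keto ester (C6=O, C7–CO2Me) by enol triflate formation, palladium-catalysed reduction and saponification; the C6 ketone is a temporary oxidation level that ends as the C6=C7 alkene.
3. The only ring is closed across C4–C5 by intramolecular SN2 alkylation of an acetoacetate-type dianion on a (Z)-allylic chloride. The enabling feature: C5 is the γ-carbon of the C7 carboxyl (C5–C6=C7–CO2H) and C4 is the allylic CH2 of the (Z)-C2=C3 alkene, so a carbonyl at C6 makes C5 the terminal carbon of a 1,3-dicarbonyl dianion and C4 an unhindered SN2 site.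
4. The acyclic precursor is built linearly: methyl acetoacetate (C5–C7) on a C8 chloride; Still–Gennari olefination for (Z)-C2=C3; Johnson–Claisen rearrangement with 1,3-chirality transfer for C14 (R) and (E)-C15=C16; asymmetric allylboration for the transferring carbinol; zirconium-catalysed carboalumination with oxirane opening for (E)-C10=C11.
5. Ring order: one ring only, the 14-membered carbocycle, formed in step 14.

Key step: step 14

Remark: the acyclic and cyclic β-keto esters are carried as mixtures of C7 epimers (and enol forms); this has no consequence because C7 becomes sp2 before the end.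

## Route

Step 1
Reactants: 1 tert-butyldimethyl(pent-4-yn-1-yloxy)silane; 2 oxirane
Product: 5 (E)-7-[(tert-butyldimethylsilyl)oxy]-4-methylhept-3-en-1-ol, via alkenylalane 3 (not isolated), via lithium alkenylalanate 4 (not isolated)
Conditions: Me3Al, Cp2ZrCl2 (20 mol%), CH2Cl2, 0 °C to rt; volatiles removed; n-BuLi, hexane/THF, −78 to 0 °C; then 2, THF, 0 °C to rt
Reagents that add atoms: trimethylaluminium, C[Al](C)C
Why: Zirconium-catalysed carboalumination of the terminal alkyne adds methyl and aluminium syn with aluminium on the terminal carbon, and the derived alanate should open oxirane with retention, which sets the (E)-C10=C11 alkene and brings in C8–C9.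

Step 2
Reactants: 5 (E)-7-[(tert-butyldimethylsilyl)oxy]-4-methylhept-3-en-1-ol
Product: 7 (E)-tert-butyl[(7-chloro-4-methylhept-4-en-1-yl)oxy]dimethylsilane, via mesylate 6 (not isolated)
Conditions: MsCl, Et3N, CH2Cl2, 0 °C; then LiCl, DMF, 60 °C
Reagents that add atoms: lithium chloride, [Li+].[Cl-]
Why: Mesylation followed by SN2 displacement with chloride at the primary carbon should install a C8 leaving group that is inert to all reagents used before step 12.

Step 3
Reactants: 7 (E)-tert-butyl[(7-chloro-4-methylhept-4-en-1-yl)oxy]dimethylsilane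
Product: 8 (E)-7-chloro-4-methylhept-4-en-1-ol
Conditions: camphorsulfonic acid (cat.), MeOH, rt
Reagents that add atoms: none
Why: Acid-catalysed methanolysis of the primary silyl ether (protecting-group cleavage) should leave the alkyl chloride and the trisubstituted alkene untouched.

Step 4
Reactants: 8 (E)-7-chloro-4-methylhept-4-en-1-ol
Product: 9 (E)-7-chloro-4-methylhept-4-enal
Conditions: TEMPO (10 mol%), PhI(OAc)2, CH2Cl2, rt
Reagents that add atoms: none
Why: The oxoammonium-mediated (TEMPO) oxidation of a primary alcohol should stop at the aldehyde and tolerates the alkene and the chloride.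

Step 5
Reactants: 9 (E)-7-chloro-4-methylhept-4-enal; 10 2-(triphenyl-λ5-phosphanylidene)propanal
Product: 11 (2E,6E)-9-chloro-2,6-dimethylnona-2,6-dienal
Conditions: toluene, 90 °C
Reagents that add atoms: none
Why: Wittig olefination with the stabilised α-methyl formyl ylide should give the (E)-2-methyl enal, whose geometry is needed for the chirality transfer in step 8.

Step 6
Reactants: 11 (2E,6E)-9-chloro-2,6-dimethylnona-2,6-dienal
Product: 13 (4R,5E,9E)-12-chloro-5,9-dimethyldodeca-1,5,9-trien-4-ol, via borinate ester 12 (not isolated)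
Conditions: B-allyldiisopinocampheylborane of the (−)-α-pinene series (commercial solution), Et2O, −78 °C; then NaOH, H2O2, 0 °C to rt
Reagents that add atoms: B-allyldiisopinocampheylborane, (−)-α-pinene series, C=CCB([C@H]1C[C@H]2C[C@@H]([C@@H]1C)C2(C)C)[C@H]1C[C@H]2C[C@@H]([C@@H]1C)C2(C)C
Why: Asymmetric allylboration (Brown allylation) through a closed six-membered chair transition state, in which the isopinocampheyl groups direct the allyl group to the Re face of the aldehyde, should set the C16 carbinol as R; oxidative work-up releases the alcohol.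

Step 7
Reactants: 13 (4R,5E,9E)-12-chloro-5,9-dimethyldodeca-1,5,9-trien-4-ol; 14 2-methylbut-2-ene
Product: 15 (5R,6E,10E)-13-chloro-2,6,10-trimethyltrideca-2,6,10-trien-5-ol
Conditions: 14 (excess), RuCl2(=CHPh)(PCy3)(H2IMes) (second-generation Grubbs catalyst, 5 mol%), CH2Cl2, 40 °C
Reagents that add atoms: none
Why: Cross-metathesis of the only monosubstituted alkene with 2-methylbut-2-ene should convert the allyl group into the prenyl terminus (C18=C19) with loss of propene, the trisubstituted alkenes being inert.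

Step 8
Reactants: 15 (5R,6E,10E)-13-chloro-2,6,10-trimethyltrideca-2,6,10-trien-5-ol; 16 1,1,1-trimethoxyethane
Product: 18 methyl (3R,4E)-3-[(3E)-6-chloro-3-methylhex-3-en-1-yl]-4,8-dimethylnona-4,7-dienoate, via ketene acetal 17 (not isolated)
Conditions: 16 (excess), EtCO2H (cat.), xylene, 140 °C, MeOH distilled off
Reagents that add atoms: none
Why: Johnson–Claisen rearrangement through a chair transition state with the C17 substituent pseudo-equatorial should form the C1–C14 bond suprafacially, so the (R) configuration of C16 is transferred across the (E)-C14=C15 alkene to C14 (R) and the new C15=C16 alkene is formed E.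

Step 9
Reactants: 18 methyl (3R,4E)-3-[(3E)-6-chloro-3-methylhex-3-en-1-yl]-4,8-dimethylnona-4,7-dienoate
Product: 19 (3R,4E)-3-[(3E)-6-chloro-3-methylhex-3-en-1-yl]-4,8-dimethylnona-4,7-dienal
Conditions: i-Bu2AlH (1.1 equiv), CH2Cl2, −78 °C; aq. potassium sodium tartrate
Reagents that add atoms: none
Why: Partial reduction of the methyl ester with i-Bu2AlH at low temperature should stop at the aldehyde because the aluminium hemiacetal survives until work-up; C14 is β to the carbonyl and cannot epimerise.

Step 10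
Reactants: 19 (3R,4E)-3-[(3E)-6-chloro-3-methylhex-3-en-1-yl]-4,8-dimethylnona-4,7-dienal; 20 ethyl 2-[bis(2,2,2-trifluoroethoxy)phosphoryl]propanoate
Product: 21 ethyl (2Z,5R,6E)-5-[(3E)-6-chloro-3-methylhex-3-en-1-yl]-2,6,10-trimethylundeca-2,6,9-trienoate
Conditions: KN(SiMe3)2, 18-crown-6, THF, −78 °C
Reagents that add atoms: none
Why: Still–Gennari olefination with the bis(trifluoroethyl) phosphonopropionate under dissociating conditions should give the (Z)-2-methyl enoate under kinetic control, which fixes the (Z)-C2=C3 alkene.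

Step 11
Reactants: 21 ethyl (2Z,5R,6E)-5-[(3E)-6-chloro-3-methylhex-3-en-1-yl]-2,6,10-trimethylundeca-2,6,9-trienoate
Product: 22 (2Z,5R,6E)-5-[(3E)-6-chloro-3-methylhex-3-en-1-yl]-2,6,10-trimethylundeca-2,6,9-trien-1-ol
Conditions: i-Bu2AlH (2.5 equiv), CH2Cl2, −78 °C; aq. potassium sodium tartrate
Reagents that add atoms: none
Why: 1,2-Reduction of the conjugated ester with i-Bu2AlH should give the (Z)-allylic alcohol without touching the alkyl chloride or the alkene geometry.

Step 12
Reactants: 22 (2Z,5R,6E)-5-[(3E)-6-chloro-3-methylhex-3-en-1-yl]-2,6,10-trimethylundeca-2,6,9-trien-1-ol; 23 methyl 3-oxobutanoate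
Product: 25 methyl (5E,9R,11Z)-2-acetyl-13-hydroxy-6,12-dimethyl-9-[(2E)-6-methylhepta-2,5-dien-2-yl]trideca-5,11-dienoate, via primary iodide 24 (not isolated)
Conditions: 23 (3 equiv), K2CO3, NaI (20 mol%), acetone, reflux
Reagents that add atoms: none
Why: Acetoacetic ester alkylation, in which the potassium enolate of 23 should C-alkylate the primary iodide formed in situ by Finkelstein exchange while the excess of 23 suppresses dialkylation; the new C7 stereocentre is uncontrolled and irrelevant.

Step 13
Reactants: 25 methyl (5E,9R,11Z)-2-acetyl-13-hydroxy-6,12-dimethyl-9-[(2E)-6-methylhepta-2,5-dien-2-yl]trideca-5,11-dienoate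
Product: 27 methyl (5E,9R,11Z)-2-acetyl-13-chloro-6,12-dimethyl-9-[(2E)-6-methylhepta-2,5-dien-2-yl]trideca-5,11-dienoate, via allylic mesylate 26 (not isolated)
Conditions: MsCl, 2,4,6-collidine, LiCl, DMF, 0 °C
Reagents that add atoms: lithium chloride, [Li+].[Cl-]
Why: Mesylation in the presence of chloride (allylic alcohol to allylic chloride by SN2) should give the primary (Z)-allylic chloride without allylic transposition or loss of geometry, the β-keto ester not being enolised by collidine.

Step 14
Reactants: 27 methyl (5E,9R,11Z)-2-acetyl-13-chloro-6,12-dimethyl-9-[(2E)-6-methylhepta-2,5-dien-2-yl]trideca-5,11-dienoate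
Product: 29 methyl (5Z,8R,11E)-5,11-dimethyl-8-[(2E)-6-methylhepta-2,5-dien-2-yl]-2-oxocyclotetradeca-5,11-diene-1-carboxylate, via dilithium dianion 28 (not isolated)
Conditions: LiN(i-Pr)2 (commercial solution, 2.3 equiv), THF, −78 °C, slow addition of 27 (final 2 mM); −78 to 0 °C; aq. NH4Cl
Reagents that add atoms: none
Why: LiN(i-Pr)2 removes first the C7–H and then a C5–H of the acetyl group to give the 1,3-dicarbonyl dianion 28, whose terminal C5 carbanion is far more nucleophilic than the stabilised C7/O centre and displaces chloride from the primary allylic C4 in an intramolecular SN2 reaction. The closest known reaction type is the γ-alkylation of acetoacetate dianions with geranyl- and neryl-type halides (Weiler alkylation), here run intramolecularly in the manner of the carbanion–allylic halide closures used for 14-membered terpenoid rings. The 14-membered ring is closed in the 14-exo-tet mode. The only new stereocentre is C7, which is formed without control and is erased when C6=C7 is introduced. The step needs γ- over α- or O-alkylation (secured by the dianion), SN2 over SN2' attack (primary C4 against the substituted C2 terminus), conservation of the (Z)-C2=C3 geometry (no allyl cation, radical or π-allyl metal species is involved) and ring closure over oligomerisation (high dilution with slow addition).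

Step 15
Reactants: 29 methyl (5Z,8R,11E)-5,11-dimethyl-8-[(2E)-6-methylhepta-2,5-dien-2-yl]-2-oxocyclotetradeca-5,11-diene-1-carboxylate
Product: 31 methyl (1Z,5Z,8R,11E)-5,11-dimethyl-8-[(2E)-6-methylhepta-2,5-dien-2-yl]-2-{[(trifluoromethyl)sulfonyl]oxy}cyclotetradeca-1,5,11-triene-1-carboxylate, via sodium enolate 30 (not isolated)
Conditions: NaH, THF, 0 °C; then PhNTf2, 0 °C to rt
Reagents that add atoms: N-phenylbis(trifluoromethanesulfonimide), O=S(=O)(N(c1ccccc1)S(=O)(=O)C(F)(F)F)C(F)(F)F
Why: Deprotonation gives the sodium-chelated enolate with the enolate oxygen and the ester carbonyl cis, so O-sulfonylation should give the (Z)-enol triflate, which stores the C6=C7 geometry.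

Step 16
Reactants: 31 methyl (1Z,5Z,8R,11E)-5,11-dimethyl-8-[(2E)-6-methylhepta-2,5-dien-2-yl]-2-{[(trifluoromethyl)sulfonyl]oxy}cyclotetradeca-1,5,11-triene-1-carboxylate
Product: 32 methyl (1E,5Z,8R,11E)-5,11-dimethyl-8-[(2E)-6-methylhepta-2,5-dien-2-yl]cyclotetradeca-1,5,11-triene-1-carboxylate
Conditions: Pd(OAc)2 (5 mol%), PPh3 (10 mol%), HCO2H, n-Bu3N, DMF, 60 °C
Reagents that add atoms: none
Why: Palladium-catalysed formate reduction of the enol triflate (oxidative addition to zerovalent palladium, formate-to-hydride exchange with loss of CO2, reductive elimination) should replace the triflate by hydrogen with retention, giving the (E)-enoate in which C5 is trans to the ester.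

Step 17
Reactants: 32 methyl (1E,5Z,8R,11E)-5,11-dimethyl-8-[(2E)-6-methylhepta-2,5-dien-2-yl]cyclotetradeca-1,5,11-triene-1-carboxylate
Product: 33 (1E,5Z,8R,11E)-5,11-dimethyl-8-[(2E)-6-methylhepta-2,5-dien-2-yl]cyclotetradeca-1,5,11-triene-1-carboxylic acid
Conditions: LiOH, THF/MeOH/H2O, 50 °C; then aq. HCl
Reagents that add atoms: lithium hydroxide, [Li+].[OH-]
Why: Saponification of the methyl ester followed by acidification should give the acid without touching the alkenes or the C14 stereocentre.

## Compound list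

1 | tert-butyldimethyl(pent-4-yn-1-yloxy)silane | C#CCCCO[Si](C)(C)C(C)(C)C | starting material
2 | oxirane | C1CO1 | starting material
3 | (E)-{5-[(tert-butyldimethylsilyl)oxy]-2-methylpent-1-en-1-yl}dimethylalumane | C[Al](C)/C=C(\C)CCCO[Si](C)(C)C(C)(C)C | intermediate
4 | lithium butyl{(E)-5-[(tert-butyldimethylsilyl)oxy]-2-methylpent-1-en-1-yl}dimethylalanate | [Li+].CCCC[Al-](C)(C)/C=C(\C)CCCO[Si](C)(C)C(C)(C)C | intermediate
5 | (E)-7-[(tert-butyldimethylsilyl)oxy]-4-methylhept-3-en-1-ol | OCC/C=C(\C)CCCO[Si](C)(C)C(C)(C)C | intermediate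
6 | (E)-7-[(tert-butyldimethylsilyl)oxy]-4-methylhept-3-en-1-yl methanesulfonate | CS(=O)(=O)OCC/C=C(\C)CCCO[Si](C)(C)C(C)(C)C | intermediate
7 | (E)-tert-butyl[(7-chloro-4-methylhept-4-en-1-yl)oxy]dimethylsilane | ClCC/C=C(\C)CCCO[Si](C)(C)C(C)(C)C | intermediate
8 | (E)-7-chloro-4-methylhept-4-en-1-ol | ClCC/C=C(\C)CCCO | intermediate
9 | (E)-7-chloro-4-methylhept-4-enal | ClCC/C=C(\C)CCC=O | intermediate
10 | 2-(triphenyl-λ5-phosphanylidene)propanal | CC(C=O)=P(c1ccccc1)(c1ccccc1)c1ccccc1 | starting material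
11 | (2E,6E)-9-chloro-2,6-dimethylnona-2,6-dienal | ClCC/C=C(\C)CC/C=C(\C)C=O | intermediate
12 | (4R,5E,9E)-12-chloro-5,9-dimethyldodeca-1,5,9-trien-4-yl diisopinocampheylborinate | ClCC/C=C(\C)CC/C=C(\C)[C@@H](CC=C)OB([C@H]1C[C@H]2C[C@@H]([C@@H]1C)C2(C)C)[C@H]1C[C@H]2C[C@@H]([C@@H]1C)C2(C)C | intermediate
13 | (4R,5E,9E)-12-chloro-5,9-dimethyldodeca-1,5,9-trien-4-ol | ClCC/C=C(\C)CC/C=C(\C)[C@H](O)CC=C | intermediate
14 | 2-methylbut-2-ene | CC=C(C)C | starting material
15 | (5R,6E,10E)-13-chloro-2,6,10-trimethyltrideca-2,6,10-trien-5-ol | ClCC/C=C(\C)CC/C=C(\C)[C@H](O)CC=C(C)C | intermediate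
16 | 1,1,1-trimethoxyethane | CC(OC)(OC)OC | starting material
17 | (5R,6E,10E)-13-chloro-5-[(1-methoxyethenyl)oxy]-2,6,10-trimethyltrideca-2,6,10-triene | C=C(OC)O[C@H](CC=C(C)C)/C(C)=C/CC/C(C)=C/CCCl | intermediate
18 | methyl (3R,4E)-3-[(3E)-6-chloro-3-methylhex-3-en-1-yl]-4,8-dimethylnona-4,7-dienoate | COC(=O)C[C@@H](CC/C(C)=C/CCCl)/C(C)=C/CC=C(C)C | intermediate
19 | (3R,4E)-3-[(3E)-6-chloro-3-methylhex-3-en-1-yl]-4,8-dimethylnona-4,7-dienal | O=CC[C@@H](CC/C(C)=C/CCCl)/C(C)=C/CC=C(C)C | intermediate
20 | ethyl 2-[bis(2,2,2-trifluoroethoxy)phosphoryl]propanoate | CCOC(=O)C(C)P(=O)(OCC(F)(F)F)OCC(F)(F)F | starting material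
21 | ethyl (2Z,5R,6E)-5-[(3E)-6-chloro-3-methylhex-3-en-1-yl]-2,6,10-trimethylundeca-2,6,9-trienoate | CCOC(=O)/C(C)=C\C[C@@H](CC/C(C)=C/CCCl)/C(C)=C/CC=C(C)C | intermediate
22 | (2Z,5R,6E)-5-[(3E)-6-chloro-3-methylhex-3-en-1-yl]-2,6,10-trimethylundeca-2,6,9-trien-1-ol | OC/C(C)=C\C[C@@H](CC/C(C)=C/CCCl)/C(C)=C/CC=C(C)C | intermediate
23 | methyl 3-oxobutanoate (methyl acetoacetate) | COC(=O)CC(C)=O | starting material
24 | (2Z,5R,6E)-5-[(3E)-6-iodo-3-methylhex-3-en-1-yl]-2,6,10-trimethylundeca-2,6,9-trien-1-ol | OC/C(C)=C\C[C@@H](CC/C(C)=C/CCI)/C(C)=C/CC=C(C)C | intermediate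
25 | methyl (5E,9R,11Z)-2-acetyl-13-hydroxy-6,12-dimethyl-9-[(2E)-6-methylhepta-2,5-dien-2-yl]trideca-5,11-dienoate | COC(=O)C(C(C)=O)CC/C=C(\C)CC[C@H](C/C=C(/C)CO)/C(C)=C/CC=C(C)C | intermediate
26 | methyl (5E,9R,11Z)-2-acetyl-6,12-dimethyl-9-[(2E)-6-methylhepta-2,5-dien-2-yl]-13-[(methylsulfonyl)oxy]trideca-5,11-dienoate | COC(=O)C(C(C)=O)CC/C=C(\C)CC[C@H](C/C=C(/C)COS(C)(=O)=O)/C(C)=C/CC=C(C)C | intermediate
27 | methyl (5E,9R,11Z)-2-acetyl-13-chloro-6,12-dimethyl-9-[(2E)-6-methylhepta-2,5-dien-2-yl]trideca-5,11-dienoate | COC(=O)C(C(C)=O)CC/C=C(\C)CC[C@H](C/C=C(/C)CCl)/C(C)=C/CC=C(C)C | intermediate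
28 | dilithium 1,3-dienolate (dianion) of 27 | [Li+].[Li+].COC([O-])=C(CC/C=C(\C)CC[C@H](C/C=C(/C)CCl)/C(C)=C/CC=C(C)C)C([O-])=C | intermediate
29 | methyl (5Z,8R,11E)-5,11-dimethyl-8-[(2E)-6-methylhepta-2,5-dien-2-yl]-2-oxocyclotetradeca-5,11-diene-1-carboxylate | COC(=O)C1CC/C=C(\C)CC[C@@H](/C(C)=C/CC=C(C)C)C/C=C(/C)CCC1=O | intermediate
30 | sodium (1Z)-enolate of 29 | [Na+].COC(=O)/C1=C(\[O-])CC/C(C)=C\C[C@H](/C(C)=C/CC=C(C)C)CC/C(C)=C/CC1 | intermediate
31 | methyl (1Z,5Z,8R,11E)-5,11-dimethyl-8-[(2E)-6-methylhepta-2,5-dien-2-yl]-2-{[(trifluoromethyl)sulfonyl]oxy}cyclotetradeca-1,5,11-triene-1-carboxylate | COC(=O)/C1=C(\OS(=O)(=O)C(F)(F)F)CC/C(C)=C\C[C@H](/C(C)=C/CC=C(C)C)CC/C(C)=C/CC1 | intermediate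
32 | methyl (1E,5Z,8R,11E)-5,11-dimethyl-8-[(2E)-6-methylhepta-2,5-dien-2-yl]cyclotetradeca-1,5,11-triene-1-carboxylate | COC(=O)/C1=C/CC/C(C)=C\C[C@H](/C(C)=C/CC=C(C)C)CC/C(C)=C/CC1 | intermediate
33 | (1E,5Z,8R,11E)-5,11-dimethyl-8-[(2E)-6-methylhepta-2,5-dien-2-yl]cyclotetradeca-1,5,11-triene-1-carboxylic acid | CC(C)=CC/C=C(\C)[C@H]1C/C=C(/C)CC/C=C(/C(=O)O)CC/C=C(\C)CC1 | target

## Step count and risks

Total step count: 17. Longest linear sequence: 17 steps (1 to 33).

Steps most likely to fail:

1. Step 14. Intermolecular alkylation (oligomerisation) may outrun the 14-membered ring closure, or the amide base may consume the allylic chloride before the dianion has formed. The fallback sets out from 22 and comes back at 29. Alcohol 22 would be converted (MsCl, LiCl, 2,4,6-collidine, DMF, 0 °C) into the allylic/alkyl bis-chloride F1. The dianion of methyl acetoacetate 23 (NaH, then n-BuLi, THF, 0 °C) would be alkylated at its terminal carbon by the allylic chloride of F1 only, which makes the same C4–C5 bond intermolecularly under the standard conditions and gives the ω-chloro β-keto ester F2. The ring would then be closed at C7–C8 by intramolecular C-alkylation of the β-keto ester (NaI, Cs2CO3, MeCN, 70 °C, high dilution) to give 29.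

2. Step 15. O-sulfonylation of the hindered, stabilised enolate may be slow or may proceed without control of the enol geometry, which the stereoretentive reduction of step 16 would carry into the alkene. The fallback sets out from 29 and comes back at 32. Reduction of the ketone (NaBH4, MeOH, 0 °C) would give the β-hydroxy ester F3 as a diastereomer mixture. Mesylation (MsCl, Et3N, CH2Cl2) would give the mesylate F4, and E1cB elimination with DBU (toluene, rt) should give the conjugated ester 32 under thermodynamic control, with C5 trans to the ester.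

3. Step 1. Transfer of the alkenyl group from the alanate to oxirane may be incomplete or may compete with butyl or methyl transfer and protonolysis. The fallback sets out from 1 and comes back at 5. The same carboalumination would be quenched with I2 to give the isolable vinyl iodide F5. Iodine–lithium exchange (t-BuLi, Et2O, −78 °C) and opening of oxirane 2 in the presence of BF3·OEt2 would then give 5 with retention of the alkene geometry.

## Further compounds

F1 | step 14 | (2Z,5R,6E)-1-chloro-5-[(3E)-6-chloro-3-methylhex-3-en-1-yl]-2,6,10-trimethylundeca-2,6,9-triene | ClC/C(C)=C\C[C@@H](CC/C(C)=C/CCCl)/C(C)=C/CC=C(C)C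
F2 | step 14 | methyl (6Z,9R,10E)-9-[(3E)-6-chloro-3-methylhex-3-en-1-yl]-6,10,14-trimethyl-3-oxopentadeca-6,10,13-trienoate | COC(=O)CC(=O)CC/C(C)=C\C[C@@H](CC/C(C)=C/CCCl)/C(C)=C/CC=C(C)C
F3 | step 15 | methyl (5Z,8R,11E)-2-hydroxy-5,11-dimethyl-8-[(2E)-6-methylhepta-2,5-dien-2-yl]cyclotetradeca-5,11-diene-1-carboxylate | COC(=O)C1CC/C=C(\C)CC[C@@H](/C(C)=C/CC=C(C)C)C/C=C(/C)CCC1O
F4 | step 15 | methyl (5Z,8R,11E)-5,11-dimethyl-8-[(2E)-6-methylhepta-2,5-dien-2-yl]-2-[(methylsulfonyl)oxy]cyclotetradeca-5,11-diene-1-carboxylate | COC(=O)C1CC/C=C(\C)CC[C@@H](/C(C)=C/CC=C(C)C)C/C=C(/C)CCC1OS(C)(=O)=O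
F5 | step 1 | (E)-tert-butyl[(5-iodo-4-methylpent-4-en-1-yl)oxy]dimethylsilane | I/C=C(\C)CCCO[Si](C)(C)C(C)(C)C
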